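Both C5 units are traced back to tertiary aryl ethers. In ring A, C8 is ortho to C8a–O1, whose other ortho carbon C4a is blocked by acyl carbon C4; in ring B the pyran bridges O4' and C5'. The precursor is therefore an open-chain, fully etherified chalcone with a 1,1-dimethylallyl group on the future O1 and a 1,1-dimethylpropargyl group on the future O4'. One thermolysis moves the allyl unit to the future C8, which at the same time uncovers the phenol needed for ring C, and turns the propargyl ether into the 2,2-dimethylpyran. Ring C and its only stereocentre C2 are then made by catalytic asymmetric oxa-Michael closure, followed by non-basic deprotection.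

Key step: step 7

The pseudo-enantiomer of the cinchona thiourea is chosen so as to give the (2S) product in step 8. The sense is checked by CD, where a (2S)-flavanone is expected to show a positive band near 330 nm and a negative one near 290 nm.

Locants: chalcone numbering is used for 9 to 16 (ring A primed, ring B unprimed) and flavanone numbering for 17 to 19 (ring B primed).

Step 1
Reactants: 1 2,4-dihydroxyacetophenone
Product: 2 2-hydroxy-4-(methoxymethoxy)acetophenone
Conditions: MOMCl (1.1 equiv), K2CO3, acetone, 0 °C to rt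
Reagents that add atoms: chloromethyl methyl ether (MOMCl), COCCl
Why: Phenol O-alkylation of the Williamson type, in which the 2-OH is hydrogen-bonded to the acetyl oxygen, so a weak base and about one equivalent of MOMCl should etherify only the free and more acidic 4-OH.

Step 2
Reactants: 2 2-hydroxy-4-(methoxymethoxy)acetophenone; 3 3-chloro-3-methylbut-1-yne
Product: 4 4-(methoxymethoxy)-2-(2-methylbut-3-yn-2-yloxy)acetophenone
Conditions: 3 (2 equiv), DBU (2.2 equiv), CuCl2·2H2O (2 mol %), MeCN, 0 °C to rt; evaporation below 35 °C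
Reagents that add atoms: none
Why: Copper-catalysed propargylic etherification, in which DBU fully ionises the chelated phenol and the copper acetylide of 3 loses chloride to an allenylidene-type electrophile that the phenoxide captures at its tertiary carbon, so no SN2 attack on a tertiary halide is required.

Step 3
Reactants: 4 4-(methoxymethoxy)-2-(2-methylbut-3-yn-2-yloxy)acetophenone
Product: 5 4-(methoxymethoxy)-2-(2-methylbut-3-en-2-yloxy)acetophenone
Conditions: H2 (1 atm, stopped at 1 equiv), Pd/CaCO3 poisoned with Pb(OAc)2 (Lindlar catalyst), quinoline, EtOAc, 20 °C; Et3N-deactivated silica, bath below 35 °C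
Reagents that add atoms: none
Why: Lindlar semihydrogenation, where the poisoned surface should add one equivalent of H2 to the terminal alkyne and release the alkene, leave aryl ketone, MOM acetal and allylic C–O bond alone, and stay too cold for an early Claisen shift.

Step 4
Reactants: 6 2,4-dihydroxybenzaldehyde; 3 3-chloro-3-methylbut-1-yne
Product: 7 2-hydroxy-4-(2-methylbut-3-yn-2-yloxy)benzaldehyde
Conditions: 3 (1.2 equiv), DBU (1.2 equiv), CuCl2·2H2O (2 mol %), MeCN, 0 °C
Reagents that add atoms: none
Why: The same copper-catalysed propargylic etherification, directed to O4 because that hydroxyl is para to the formyl group, more acidic and not chelated, so a near-stoichiometric charge of base ionises it alone.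

Step 5
Reactants: 7 2-hydroxy-4-(2-methylbut-3-yn-2-yloxy)benzaldehyde
Product: 8 2-(methoxymethoxy)-4-(2-methylbut-3-yn-2-yloxy)benzaldehyde
Conditions: MOMCl (2 equiv), iPr2NEt (3 equiv), CH2Cl2, 0 °C to rt
Reagents that add atoms: chloromethyl methyl ether (MOMCl), COCCl
Why: Phenol O-alkylation with an amine base that leaves the terminal alkyne C–H untouched, and the cap keeps a phenoxide from deactivating the aldehyde in step 6 and later shields C3 of ring B.

Step 6
Reactants: 5 4-(methoxymethoxy)-2-(2-methylbut-3-en-2-yloxy)acetophenone; 8 2-(methoxymethoxy)-4-(2-methylbut-3-yn-2-yloxy)benzaldehyde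
Product: 10 (E)-1-[4-(methoxymethoxy)-2-(2-methylbut-3-en-2-yloxy)phenyl]-3-[2-(methoxymethoxy)-4-(2-methylbut-3-yn-2-yloxy)phenyl]prop-2-en-1-one, via aldol adduct 9 (not isolated)
Conditions: KOH (4 equiv), EtOH, 0 °C to rt, Ar, dark; poured into cold aq NH4Cl
Reagents that add atoms: none
Why: Claisen–Schmidt condensation (crossed aldol, then E1cB loss of water) between the only enolisable partner and the only aldehyde, which should give the more stable E-enone; because every phenol is etherified, no phenoxide slows enolisation and ring C cannot close early, and room temperature lies below the onset of both rearrangements.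

Step 7
Reactants: 10 bis-ether (E)-chalcone
Product: 16 (E)-1-[2-hydroxy-4-(methoxymethoxy)-3-(3-methylbut-2-enyl)phenyl]-3-[7-(methoxymethoxy)-2,2-dimethyl-2H-chromen-6-yl]prop-2-en-1-one, via ring A prenyl dienone 11 (not isolated), via prenylphenol propargyl ether chalcone 12 (not isolated), via ring B allenyl dienone 13 (not isolated), via allenylphenol chalcone 14 (not isolated), via ortho-quinone methide 15 (not isolated)
Conditions: degassed mesitylene (0.02 M), BHT (cat.), base-washed glassware, Ar, dark; 115 °C until 10 is consumed, then 160 °C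
Reagents that add atoms: none
Why: Near 115 °C the 1,1-dimethylallyl ether on O2' should undergo an aromatic Claisen rearrangement through a chair-like [3,3] transition state that joins its CH2 terminus to C3' (dienone 11), and tautomerisation then gives phenol 12, held by a hydrogen bond to the ketone. Near 160 °C the 1,1-dimethylpropargyl ether on O4 should follow the propargyl Claisen cascade: [3,3] shift to allenyl dienone 13, enolisation to allenylphenol 14 and a [1,5]-hydrogen shift to ortho-quinone methide 15. The one ring closed here, the 2,2-dimethylpyran fused to ring B, forms by thermal oxa-6π electrocyclisation of 15, which remakes an O4–CMe2 bond. Both halves are the standard thermal rearrangements of tertiary allyl aryl ethers to ortho-prenylphenols and of tertiary propargyl aryl ethers to 2,2-dimethylchromenes, run here one after the other in the same flask; no stereocentre survives, since the sp3 ring carbons of 11 and 13 are lost on rearomatisation. Site selectivity is needed on both rings: on ring A it is structural, because the other carbon ortho to O2' (C1') carries the acyl group and cannot rearomatise, whereas on ring B, where C3 and C5 are both open, C5 should win because a meta alkoxy group steers Claisen shifts to the carbon para to itself, C3 is wedged between two alkoxy groups, and no hydrogen-bonded chelate is left to favour C3. Chemoselectivity rests on the absence of any acid, base or metal, so the enone, both MOM acetals and the new alkenes meet only heat in a neutral hydrocarbon.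

Step 8
Reactants: 16 3'-prenyl-2'-hydroxy chromeno-chalcone
Product: 17 (2S)-7-(methoxymethoxy)-2-[7-(methoxymethoxy)-2,2-dimethyl-2H-chromen-6-yl]-8-(3-methylbut-2-enyl)chroman-4-one
Conditions: the N-[3,5-bis(trifluoromethyl)phenyl]thiourea derived from 9-amino-9-deoxy-epi-quinine or 9-amino-9-deoxy-epi-quinidine (15 mol %, whichever delivers the (2S) product), toluene, 0 °C to 20 °C, followed by chiral HPLC and stopped before the ee begins to fall; neutral silica, recovered 16 resubmitted; recrystallisation if crystalline
Reagents that add atoms: none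
Why: Enantioselective intramolecular oxa-Michael addition (6-endo-trig), a reaction type established for 2'-hydroxychalcones, in which the quinuclidine nitrogen activates the 2'-OH while the thiourea binds the enone carbonyl, so the phenol oxygen is delivered to the Si face of C-β of the E-enone and sets C2 as S under kinetic control.

Step 9
Reactants: 17 (2S)-flavanone bis-MOM ether
Product: 19 (2S)-7-hydroxy-2-(7-hydroxy-2,2-dimethyl-2H-chromen-6-yl)-8-(3-methylbut-2-enyl)chroman-4-one, via bis(trimethylsilyl) ether 18 (not isolated)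
Conditions: TMSOTf (4 equiv), 2,2'-bipyridyl (6 equiv), MeCN, 0 °C to rt; then H2O, rt; pH 6 phosphate buffer work-up
Reagents that add atoms: none
Why: Silyl triflate/bipyridyl cleavage of aryl MOM ethers, which turns each acetal into an aryl trimethylsilyl ether that water hydrolyses, so no base (retro-oxa-Michael racemisation of C2) and no strong protic acid (prenyl-to-chroman closure, chromene damage) is ever present.

Compound list
1 | 2,4-dihydroxyacetophenone | CC(=O)c1ccc(O)cc1O | starting material
2 | 2-hydroxy-4-(methoxymethoxy)acetophenone | CC(=O)c1ccc(OCOC)cc1O | intermediate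
3 | 3-chloro-3-methylbut-1-yne | C#CC(C)(C)Cl | starting material
4 | 4-(methoxymethoxy)-2-(2-methylbut-3-yn-2-yloxy)acetophenone | CC(=O)c1ccc(OCOC)cc1OC(C)(C)C#C | intermediate
5 | 4-(methoxymethoxy)-2-(2-methylbut-3-en-2-yloxy)acetophenone | CC(=O)c1ccc(OCOC)cc1OC(C)(C)C=C | intermediate
6 | 2,4-dihydroxybenzaldehyde | O=Cc1ccc(O)cc1O | starting material
7 | 2-hydroxy-4-(2-methylbut-3-yn-2-yloxy)benzaldehyde | O=Cc1ccc(OC(C)(C)C#C)cc1O | intermediate
8 | 2-(methoxymethoxy)-4-(2-methylbut-3-yn-2-yloxy)benzaldehyde | O=Cc1ccc(OC(C)(C)C#C)cc1OCOC | intermediate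
9 | racemic aldol adduct, 3-hydroxy-1-[4-(methoxymethoxy)-2-(2-methylbut-3-en-2-yloxy)phenyl]-3-[2-(methoxymethoxy)-4-(2-methylbut-3-yn-2-yloxy)phenyl]propan-1-one (not isolated) | O=C(CC(O)c1ccc(OC(C)(C)C#C)cc1OCOC)c1ccc(OCOC)cc1OC(C)(C)C=C | intermediate
10 | (E)-1-[4-(methoxymethoxy)-2-(2-methylbut-3-en-2-yloxy)phenyl]-3-[2-(methoxymethoxy)-4-(2-methylbut-3-yn-2-yloxy)phenyl]prop-2-en-1-one | O=C(/C=C/c1ccc(OC(C)(C)C#C)cc1OCOC)c1ccc(OCOC)cc1OC(C)(C)C=C | intermediate
11 | ring A dienone: 2-acyl-5-(methoxymethoxy)-6-(3-methylbut-2-enyl)cyclohexa-2,4-dien-1-one, the acyl group being the (E)-3-arylprop-2-enoyl chain of 10 (not isolated) | O=C(/C=C/c1ccc(OC(C)(C)C#C)cc1OCOC)C1=CC=C(OCOC)C(CC=C(C)C)C1=O | intermediate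
12 | (E)-1-[2-hydroxy-4-(methoxymethoxy)-3-(3-methylbut-2-enyl)phenyl]-3-[2-(methoxymethoxy)-4-(2-methylbut-3-yn-2-yloxy)phenyl]prop-2-en-1-one (not isolated) | O=C(/C=C/c1ccc(OC(C)(C)C#C)cc1OCOC)c1ccc(OCOC)c(CC=C(C)C)c1O | intermediate
13 | ring B dienone: as 12, but ring B is a cyclohexa-2,4-dien-1-one (C4=O) with H and a 3-methylbuta-1,2-dienyl group on C5 (not isolated) | O=C(/C=C/C1=CC(C=C=C(C)C)C(=O)C=C1OCOC)c1ccc(OCOC)c(CC=C(C)C)c1O | intermediate
14 | (E)-3-[4-hydroxy-2-(methoxymethoxy)-5-(3-methylbuta-1,2-dienyl)phenyl]-1-[2-hydroxy-4-(methoxymethoxy)-3-(3-methylbut-2-enyl)phenyl]prop-2-en-1-one (not isolated) | O=C(/C=C/c1cc(C=C=C(C)C)c(O)cc1OCOC)c1ccc(OCOC)c(CC=C(C)C)c1O | intermediate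
15 | ortho-quinone methide: as 14, but ring B has C4=O and an exocyclic C5=CH–CH=CMe2 unit (not isolated) | O=C(/C=C/C1=CC(=CC=C(C)C)C(=O)C=C1OCOC)c1ccc(OCOC)c(CC=C(C)C)c1O | intermediate
16 | (E)-1-[2-hydroxy-4-(methoxymethoxy)-3-(3-methylbut-2-enyl)phenyl]-3-[7-(methoxymethoxy)-2,2-dimethyl-2H-chromen-6-yl]prop-2-en-1-one | O=C(/C=C/c1cc2c(cc1OCOC)OC(C)(C)C=C2)c1ccc(OCOC)c(CC=C(C)C)c1O | intermediate
17 | (2S)-7-(methoxymethoxy)-2-[7-(methoxymethoxy)-2,2-dimethyl-2H-chromen-6-yl]-8-(3-methylbut-2-enyl)chroman-4-one | CC(C)=CCc1c(OCOC)ccc2c1O[C@H](c1cc3c(cc1OCOC)OC(C)(C)C=C3)CC2=O | intermediate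
18 | (2S)-2-[2,2-dimethyl-7-(trimethylsilyloxy)-2H-chromen-6-yl]-8-(3-methylbut-2-enyl)-7-(trimethylsilyloxy)chroman-4-one (not isolated) | CC(C)=CCc1c(O[Si](C)(C)C)ccc2c1O[C@H](c1cc3c(cc1O[Si](C)(C)C)OC(C)(C)C=C3)CC2=O | intermediate
19 | (2S)-7-hydroxy-2-(7-hydroxy-2,2-dimethyl-2H-chromen-6-yl)-8-(3-methylbut-2-enyl)chroman-4-one (CNP0279510.1) | CC(C)=CCc1c(O)ccc2c1O[C@H](c1cc3c(cc1O)OC(C)(C)C=C3)CC2=O | target

Total step count: 9
Longest linear sequence: 7 (steps 1, 2, 3, 6, 7, 8, 9)

Steps most likely to fail

Step 7. Several things may go wrong.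
- The propargyl shift on ring B may divide between C5 and C3.
- The tertiary allyl group may be lost by elimination before it migrates.
- Long heating may close ring C without facial control.

The fallback separates the two rearrangements and runs the ring B cascade on a small fragment whose C3 is blocked.
- Setting out from 6, iodination between the two hydroxyl groups (I2, HIO3, aq EtOH) should give 2,4-dihydroxy-3-iodobenzaldehyde F1.
- Etherification with 3 under the conditions of step 4 gives 2-hydroxy-3-iodo-4-(2-methylbut-3-yn-2-yloxy)benzaldehyde F2.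
- Heating (xylene, 140 °C) can then deliver the C5 unit only to C5 and gives 7-hydroxy-8-iodo-2,2-dimethyl-2H-chromene-6-carbaldehyde F3.
- Hydrodeiodination (Pd(OAc)2, PPh3, HCO2H, Et3N, DMF, 50 °C) gives 7-hydroxy-2,2-dimethyl-2H-chromene-6-carbaldehyde F4.
- MOM protection as in step 5 gives 7-(methoxymethoxy)-2,2-dimethyl-2H-chromene-6-carbaldehyde F5.
- Claisen–Schmidt condensation with 5 as in step 6 gives the chromeno-chalcone 2'-O-(1,1-dimethylallyl) ether F6.
- F6 needs only the low-temperature allyl Claisen rearrangement (toluene, 110 °C) to rejoin the route at 16.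

Step 8. The addition may be slow, because the 2,4-dioxygenated ring B lowers the electrophilicity of C-β and the phenol is locked in a chelate. Facial selectivity on an unactivated chalcone may be modest. The ee may also erode as the reversible closure nears equilibrium.

The fallback moves stereocontrol from the ring closure to a kinetic resolution.
- Setting out from 16, NaOAc in refluxing EtOH closes ring C without control and gives the racemic bis-MOM flavanone F7.
- Asymmetric transfer hydrogenation follows (Cp*RhCl[(R,R)-TsDPEN], 1 mol %, HCO2H/Et3N 5:2, EtOAc, rt), taken just past half conversion.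
- This should reduce the (2R) enantiomer, in which delivery of hydride to form a (4R) carbinol comes anti to the 2-aryl group, to the (2R,4R)-cis-flavan-4-ol bis-MOM ether F8.
- The (2S) ketone is left untouched. It is 17, and the route is rejoined there after chromatography and a CD check.
- F8 can be recycled: Dess–Martin oxidation gives the (2R)-flavanone bis-MOM ether F9, and KOH in EtOH followed by cold acidification opens F9 to 16.

Step 2. O-alkylation of the hindered, chelated phenol may be sluggish, and dehydrochlorination of the tertiary chloride may consume the reagent. The fallback installs the allyl ether directly by π-allyl chemistry. Setting out from 2, tert-butyl 2-methylbut-3-en-2-yl carbonate and Pd(PPh3)4 (THF, 0 °C) should effect a decarboxylative O-allylation in which the phenoxide attacks the more substituted terminus of the dimethylallyl palladium cation under kinetic control. The route is rejoined at 5, with 4 and the semihydrogenation bypassed.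

Further compounds
F1 | step 7 | 2,4-dihydroxy-3-iodobenzaldehyde | O=Cc1ccc(O)c(I)c1O
F2 | step 7 | 2-hydroxy-3-iodo-4-(2-methylbut-3-yn-2-yloxy)benzaldehyde | O=Cc1ccc(OC(C)(C)C#C)c(I)c1O
F3 | step 7 | 7-hydroxy-8-iodo-2,2-dimethyl-2H-chromene-6-carbaldehyde | O=Cc1cc2c(c(I)c1O)OC(C)(C)C=C2
F4 | step 7 | 7-hydroxy-2,2-dimethyl-2H-chromene-6-carbaldehyde | O=Cc1cc2c(cc1O)OC(C)(C)C=C2
F5 | step 7 | 7-(methoxymethoxy)-2,2-dimethyl-2H-chromene-6-carbaldehyde | O=Cc1cc2c(cc1OCOC)OC(C)(C)C=C2
F6 | step 7 | (E)-1-[4-(methoxymethoxy)-2-(2-methylbut-3-en-2-yloxy)phenyl]-3-[7-(methoxymethoxy)-2,2-dimethyl-2H-chromen-6-yl]prop-2-en-1-one | O=C(/C=C/c1cc2c(cc1OCOC)OC(C)(C)C=C2)c1ccc(OCOC)cc1OC(C)(C)C=C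
F7 | step 8 | racemic 7-(methoxymethoxy)-2-[7-(methoxymethoxy)-2,2-dimethyl-2H-chromen-6-yl]-8-(3-methylbut-2-enyl)chroman-4-one | CC(C)=CCc1c(OCOC)ccc2c1OC(c1cc3c(cc1OCOC)OC(C)(C)C=C3)CC2=O
F8 | step 8 | (2R,4R)-7-(methoxymethoxy)-2-[7-(methoxymethoxy)-2,2-dimethyl-2H-chromen-6-yl]-8-(3-methylbut-2-enyl)chroman-4-ol | CC(C)=CCc1c(OCOC)ccc2c1O[C@@H](c1cc3c(cc1OCOC)OC(C)(C)C=C3)C[C@H]2O
F9 | step 8 | (2R)-7-(methoxymethoxy)-2-[7-(methoxymethoxy)-2,2-dimethyl-2H-chromen-6-yl]-8-(3-methylbut-2-enyl)chroman-4-one | CC(C)=CCc1c(OCOC)ccc2c1O[C@@H](c1cc3c(cc1OCOC)OC(C)(C)C=C3)CC2=O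
F0 | step 2 | none | none
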